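**Assumption:** the target SMILES has no stereocentre and no stereogenic alkene. Ardisiphenol D is achiral, so there is no enantiomer to control. The one stereocentre formed en route (C1 of 6) is racemic and is destroyed in the last step. Compound numbers follow the forward route.

## Retrosynthetic overview
1. The target, a hydroquinone mono-acetate, is an isomer of a 4-acetoxy-4-(alk-1-en-2-yl)-3-methoxycyclobutenone. The disconnection is a retro-6π/retro-4π (Moore-type ring expansion). The oxygen on the quaternary carbon stays acetylated and the ketene C=O becomes the free phenol, so no hydroquinone differentiation is needed.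
2. The cyclobutenone comes from 1,2-addition of 2-lithiopentadec-1-ene to the ketone-like carbonyl of methyl semisquarate, with the alkoxide trapped in situ by Ac2O.
3. The vinyl bromide comes from 2,3-dibromopropene and C12H25MgBr. The semisquarate comes from dimethyl squarate by reductive carbonyl transposition.
4. Ring order: the four-membered ring is bought as squarate, and the benzene ring is the only ring formed, in the final step.
5. Deliberately avoided: the benzaldehyde (o-vanillin type) Wittig/hydrogenation, para-oxidation and selective acetylation sequence.

## Route

**Step 1**
Reactants: 1, 2,3-dibromopropene; 2, dodecylmagnesium bromide (1.0 M in Et2O)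
Product: 3, 2-bromopentadec-1-ene, CH2=C(Br)–C13H27
Conditions: 1 (1.1 equiv), 2, CuI (5 mol %), Et2O/THF, 0 °C → rt, 3 h
Reagents that add atoms: dodecylmagnesium bromide (= 2), CCCCCCCCCCCC[Mg]Br
Why: This is a copper-assisted allylic substitution of the allylic C–Br by the Grignard reagent (SN2 and SN2′ give the same product), the vinylic C–Br is inert at this temperature, and CH2 + C12 gives the required C13 chain.

**Step 2**
Reactants: 4, dimethyl squarate (3,4-dimethoxycyclobut-3-ene-1,2-dione)
Product: 5, 3-methoxycyclobut-3-ene-1,2-dione (methyl semisquarate)
Conditions: LiAlH(Ot-Bu)3 (1.05 equiv), THF, −78 → −20 °C; then conc. aq HCl (cat.), CH2Cl2, rt, short contact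
Reagents that add atoms: water, O (supplies the new carbonyl oxygen in the hydrolysis; the hydride adds only H)
Why: The bulky hydride performs a single 1,2-reduction to 4-hydroxy-2,3-dimethoxycyclobutenone, and acid ionises the allylic OH to a methoxy-stabilised cation that hydrolyses with loss of MeOH, which is the known reductive carbonyl transposition of squarate esters to semisquarates.

**Step 3**
Reactants: 3, 2-bromopentadec-1-ene; 5, 3-methoxycyclobut-3-ene-1,2-dione
Product: 6, (±)-2-methoxy-4-oxo-1-(pentadec-1-en-2-yl)cyclobut-2-en-1-yl acetate. The quaternary ring carbon carries OAc and the C(=CH2)C13H27 group and sits between C(OMe)= and C=O.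
Conditions: 3, t-BuLi (2.0 equiv), Et2O, −78 °C, 30 min; cannulate into 5 (1.1 equiv), THF, −78 °C, 30 min; Ac2O (3 equiv), −78 → 0 °C; aq NaHCO3
Reagents that add atoms: acetic anhydride, CC(=O)OC(C)=O
Why: Li–Br exchange gives the vinyllithium, which adds 1,2 to the more electrophilic carbonyl (the one next to C–OMe, because the other is deactivated as a vinylogous ester), and the tertiary lithium alkoxide is O-acylated in situ; the new stereocentre is racemic and irrelevant.

**Step 4**
Reactants: 6, (±)-2-methoxy-4-oxo-1-(pentadec-1-en-2-yl)cyclobut-2-en-1-yl acetate
Product: 7, ardisiphenol D (4-hydroxy-2-methoxy-6-tridecylphenyl acetate)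
Conditions: degassed p-xylene (0.02 M), Ar, 135 °C, 2 h
Reagents that add atoms: none (6 and 7 are isomers, C22H36O4)
Why: Proposed new method: the Moore cyclobutenone ring expansion, established for 4-alkenyl-4-hydroxy/alkoxy/siloxycyclobutenones, is extended here to the 4-acetoxy compound, in which reversible conrotatory 4π opening turns the oxygen donor (OAc) outward and the alkenyl group inward, the dienylketene closes by 6π electrocyclisation (ketene carbon to =CH2) and the dienone tautomerises, so the ketene oxygen becomes the free OH flanked by two ring C–H positions, the acetate stays on the carbon between OMe and tridecyl, any ketene of the wrong geometry re-closes and is funnelled to the aromatic sink, and the stereocentre is erased.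

## Compound list
1 | 2,3-dibromopropene | C=C(Br)CBr | starting material
2 | dodecylmagnesium bromide | CCCCCCCCCCCC[Mg]Br | starting material
3 | 2-bromopentadec-1-ene | CCCCCCCCCCCCCC(Br)=C | intermediate
4 | dimethyl squarate | COC1=C(OC)C(=O)C1=O | starting material
5 | 3-methoxycyclobut-3-ene-1,2-dione | COC1=CC(=O)C1=O | intermediate
6 | (±)-2-methoxy-4-oxo-1-(pentadec-1-en-2-yl)cyclobut-2-en-1-yl acetate | CCCCCCCCCCCCCC(=C)C1(OC(C)=O)C(OC)=CC1=O | intermediate (racemic)
7 | ardisiphenol D, 4-hydroxy-2-methoxy-6-tridecylphenyl acetate | CCCCCCCCCCCCCc1cc(O)cc(OC)c1OC(C)=O | target (achiral)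

## Summary
**Total steps:** 4.
**Longest linear sequence:** 3 (1 → 3 → 6 → 7, or 4 → 5 → 6 → 7).

**Steps most likely to fail, with fallbacks**
1. **Step 4.** The acetoxy group may give poorer torquoselectivity, furanone-type by-products or acyl scrambling.
   - Quench step 3 with NH4Cl instead of Ac2O.
   - Thermolyse the free 4-hydroxycyclobutenone, which is the fully precedented variant, to 2-methoxy-6-tridecylhydroquinone.
   - Differentiate the two hydroxyls by sterics: TBSCl/imidazole on the unhindered OH, Ac2O/DMAP on the flanked OH, then HF·pyridine.
2. **Step 3.** The semisquarate C–H site may suffer competing 1,4-addition or deprotonation, the wrong carbonyl may be attacked, or the alkoxide may fragment.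
   - Abandon ring construction and use C–H functionalisation instead.
   - Acetylate commercial 2-allyl-6-methoxyphenol, then carry out cross-metathesis with 1-dodecene (Grubbs II) and hydrogenate to 2-methoxy-6-tridecylphenyl acetate.
   - Apply sterically governed Ir-catalysed C–H borylation ([Ir(OMe)cod]2/dtbpy, B2pin2) at the only C–H with no ortho substituent, which is para to OAc.
   - Oxidise the boronate mildly (NaBO3) to 7.
3. **Step 2.** Over-reduction may occur, or the labile methyl semisquarate may hydrolyse.
   - Reach 5 by a cross-coupling-type reduction instead.
   - Sequence: squaric acid → squaryl dichloride ((COCl)2, cat. DMF) → 3-chloro-4-methoxycyclobutenedione (1 equiv MeOH) → Pd(PPh3)4/Bu3SnH hydrodechlorination of the vinylogous acid chloride.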